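12.3% of the D charged was missing from the last epsilon reading, and I made that gap my way into these flasks.

| flask | D | J | temperature | remark | time |
|---|---|---|---|---|---|
| eta | 42 mM | 30 mM | 50 °C | run made earlier |  |
| epsilon | 66 mM | 30 mM | 72 °C | run made earlier |  |
| beta | 30 mM | 15 mM | 50 °C | run made earlier |  |
| north-east | 30 mM | 30.0 mM | 60 °C |  | 2.5 min |
| south-east | 30 mM | 30.0 mM | 40 °C |  | 2.5 min |
| east | 30 mM | 30.0 mM | 80 °C |  | 2.5 min |
| north | 30 mM | 30.0 mM |  | at 40 °C until 30 s, from then on at 80 °C | 2.5 min |

- eta (time / min: E / %, Q / %, D / %): 0.250: 2.2, 0, 98.5; 0.417: 2.1, 0, 97.2; 0.667: 4.3, 0, 94.6; 1.33: 7.5, 0.1, 90.7; 2.50: 10.7, 0.3, 82.4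
- epsilon (time / s: E / %, Q / %, D / %): 10.0: 4.5, 0.1, 95.5; 15.0: 5.1, 0.7, 92.2; 30.0: 9.3, 0.1, 83.5; 50.0: 10.0, 1.9, 75.8
- beta (time / min: E / %, Q / %, D / %): 0.250: 0.4, 0.1, 99.2; 0.417: 0.4, 0, 99.0; 0.667: 1.5, 0.1, 97.7; 1.33: 3.2, 1.0, 94.8; 2.50: 6.6, 0, 90.4

(scatter of a reading: 0.5 percentage points)



- which flask leads in amount of E, in percent of the D charged ("all alike" within 1.5 percentage points) (north-east / south-east / east / north / all alike)
- how much E is there at the end, in percent of the D charged: north-east
- how much E is there at the end, in percent of the D charged: south-east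
- how much E is there at the end, in percent of the D charged: east
- how much E is there at the end, in percent of the D charged: north

In eta the gap was 1.10% at 0.667 min but 6.60% at 2.50 min, so it opened as E built up. I therefore followed one molecule of D to a fork: it met J and gave E, or it met an E and the pair left the readings. With a and b the fractions of the D charge lost by each road, and taking Q as the only other fate of E:

gap = 2b, a = E + Q + b, ρ = b/a = w · 0.5E / (j − 0.5a)

Here j is the J charge as a fraction of the D charge, and mean E and mean J are taken halfway. The readings gave w as 2.77 in eta, 2.48 in epsilon and 2.58 in beta. I carried the mean of the eta and epsilon readings, w = 2.63, taken as the same at each temperature, with the beta value left beside it: the odds of the E road against the J road at equal amounts, a selectivity factor.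

At the first eta reading, with E at 2.2% and J near 0.714 of the D charge, ρ came to 0.0405, so nearly all of the lost D had gone by the J road. Through the middle E rises, J falls and ρ climbs. At the end, leaving Q aside, E is the lost fraction times (1 − ρ)/(1 + ρ).

For the clock I took the loss as first order in D and in J. From 50 °C to 72 °C the rate rose 4.82-fold, and I took its logarithm as straight in temperature. With equal charges the lost fraction is x/(1 + x), where x = 0.215 at 50 °C. My reckoning gave:

north-east: lost 30.5%, E 17.7%

south-east: lost 9.52%, E 7.70%

east: lost 64.8%, E below 25.6%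

north: lost 59.9%, E below 24.8%

I read the two hot figures as too high, since this reckoning leaves Q aside. The last Q reading in epsilon, at 72 °C, gave E a drain of 0.456 min⁻¹, a half-life of 1.52 min, shorter than the 2.5 min of the flasks. So I expected north-east to lead.

The forecast also put north-east first, but with other figures, 11.3%, 8.1%, 2.4% and 3.2% in the order above, holding that “E drains mainly to something unseen”.

The simulation gave 17.2%, 7.25%, 10.9% and 12.8%, with north-east ahead.

    D + J → E (k = 0.293 L mol⁻¹ s⁻¹, Ea = 62.0 kJ mol⁻¹)
    Q ⇌ Z (K = 0.392, k = 0.0153 s⁻¹, Ea = 102 kJ mol⁻¹, ΔH = 2.00 kJ mol⁻¹)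
    D + E → L (k = 0.523 L mol⁻¹ s⁻¹, Ea = 54.0 kJ mol⁻¹)
    E → Q (k = 0.0126 s⁻¹, Ea = 106 kJ mol⁻¹)
    (constants at 80 °C)

In north-east, each step taken net, E was made 2.87 times as fast as it was used at 1.03 min, and 1.44 times at 2.50 min, when Q and Z held 2.40%. In east, Q and Z held 24.7% at 2.50 min, and E stood below my figure. The neighbour of north-east with 7.5 mM of D, so 4.00 equiv of J, lost 31.9% of its D, and at that loss w gives E 26.6%. The computed flask holds 24.5%, with Q at 2.81%.

All runs are simulated with made-up constants; noise was put on by code.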